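Numbering: C1 (alkyne CH) to C15; O-a joins C6/C10, O-b joins C7/C13. Everything rests on reading C10(O-a)–C11H2–C12(Br) as a masked β-alkoxy ketone. The oxocane (O-b, C7–C13) is built first by ring-closing metathesis. A C12 ketone then turns its 9,10-epoxide into a γ-hydroxy enone with C10 as β-carbon. In the key step, allylboration of the C6 aldehyde frees a C6 hydroxyl that adds across the ring to C10. This one operation forms C5–C6 and O-a–C10, sets C6 and C10, and closes the tetrahydropyran and the eight-membered 1,4-dioxocane (C6, O-a, C10–C13, O-b, C7). The precursor is a monocyclic oxocenone aldehyde. Both bromides follow by invertive Appel reaction.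

Key step: step 10

Remark: in this numbering the target is 6R,7S,9S,10R,12S,13R. C9–Br and C10–O-a are cis on the oxocane (erythro), so C9–Br has to come from an SN2 inversion and not from anti addition to a Z-alkene. Compound 1 is written in its open-chain form.

Step 1
Reactants: 1 2-deoxy-D-ribose
Product: 2 (2R,3S)-hex-5-ene-1,2,3-triol
Conditions: MePPh3Br, KOt-Bu, THF, 0 °C to rt
Reagents that add atoms: methyltriphenylphosphonium bromide, C[P+](c1ccccc1)(c1ccccc1)c1ccccc1.[Br-]
Why: Wittig methylenation of the aldehyde form of the lactol should give the terminal alkene (future C9) without touching the two carbinol carbons, which become C7 (S) and C6.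

Step 2
Reactants: 2 (2R,3S)-hex-5-ene-1,2,3-triol
Product: 3 (S)-1-[(R)-2,2-dimethyl-1,3-dioxolan-4-yl]but-3-en-1-ol
Conditions: 2,2-dimethoxypropane, p-TsOH (cat.), acetone, 0 °C
Reagents that add atoms: 2,2-dimethoxypropane, COC(C)(C)OC
Why: Acid-catalysed transketalisation favours the terminal 1,2-dioxolane over the cis-disubstituted internal one, so only the C7 hydroxyl stays free and no stereocentre is touched.

Step 3
Reactants: 3 (S)-1-[(R)-2,2-dimethyl-1,3-dioxolan-4-yl]but-3-en-1-ol; 4 (S)-2-bromobutanoic acid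
Product: 6 methyl (R)-2-{(S)-1-[(R)-2,2-dimethyl-1,3-dioxolan-4-yl]but-3-enyloxy}butanoate, via sodium carboxylate 5 (not isolated)
Conditions: NaH (excess), THF–DMF, 0 °C to rt; then MeI, rt
Reagents that add atoms: iodomethane, CI
Why: Williamson etherification of the C7 alkoxide with the α-bromo carboxylate (the method used for lactyl ethers of sugars) is an SN2 displacement with inversion that turns (S)-4 into C13 (R), and the carboxylate is then O-methylated in the same flask.

Step 4
Reactants: 6 methyl (R)-2-{(S)-1-[(R)-2,2-dimethyl-1,3-dioxolan-4-yl]but-3-enyloxy}butanoate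
Product: 7 (R)-2-{(S)-1-[(R)-2,2-dimethyl-1,3-dioxolan-4-yl]but-3-enyloxy}butanal
Conditions: i-Bu2AlH (1.1 equiv), CH2Cl2, −78 °C
Reagents that add atoms: none
Why: Partial ester reduction stops at the chelated aluminium hemiacetal of the α-alkoxy ester at low temperature, so the aldehyde appears only on work-up and C13 is not epimerised.

Step 5
Reactants: 7 (R)-2-{(S)-1-[(R)-2,2-dimethyl-1,3-dioxolan-4-yl]but-3-enyloxy}butanal
Product: 8 (3R,4R)-3-{(S)-1-[(R)-2,2-dimethyl-1,3-dioxolan-4-yl]but-3-enyloxy}hept-6-en-4-ol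
Conditions: MgBr2·OEt2, allylSnBu3, CH2Cl2, −78 to −20 °C
Reagents that add atoms: allyltributylstannane, C=CC[Sn](CCCC)(CCCC)CCCC
Why: Chelation-controlled allylstannane addition (Cram chelate of magnesium between the aldehyde oxygen and O-b) sends the allyl group to the face opposite the ethyl group and should give the 12,13-syn alcohol, C12 (R).

Step 6
Reactants: 8 (3R,4R)-3-{(S)-1-[(R)-2,2-dimethyl-1,3-dioxolan-4-yl]but-3-enyloxy}hept-6-en-4-ol
Product: 9 (2R,3R,8S,Z)-8-[(R)-2,2-dimethyl-1,3-dioxolan-4-yl]-2-ethyl-3,4,7,8-tetrahydro-2H-oxocin-3-ol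
Conditions: second-generation Grubbs catalyst (5 mol %), CH2Cl2 (2 mM), reflux
Reagents that add atoms: none
Why: Ring-closing metathesis of the only two alkenes closes the Z-oxocene, helped by the gauche preference of the vicinal C–O bonds at C12/C13 and C6/C7 that folds the chain, and no stereocentre changes.

Step 7
Reactants: 9 (2R,3R,8S,Z)-8-[(R)-2,2-dimethyl-1,3-dioxolan-4-yl]-2-ethyl-3,4,7,8-tetrahydro-2H-oxocin-3-ol
Product: 10 epoxy alcohol (9,10-epoxide of 9 on the ring face of the C12 hydroxyl; 7S,9R,10S,12R,13R)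
Conditions: VO(acac)2 (5 mol %), t-BuOOH, CH2Cl2, 0 °C to rt
Reagents that add atoms: tert-butyl hydroperoxide, CC(C)(C)OO
Why: Hydroxyl-directed vanadium-catalysed epoxidation delivers oxygen from the metal alkoxide of the homoallylic C12 hydroxyl, so the epoxide should form on the face that carries this hydroxyl (9R,10S).

Step 8
Reactants: 10 epoxy alcohol
Product: 12 γ-hydroxy enone acetonide (Z-10-en-12-one with 9-OH; 7S,9R,13R), via epoxy ketone 11 (not isolated)
Conditions: Dess–Martin periodinane, CH2Cl2, 0 °C; wash; crude in CH2Cl2, DBU (0.2 equiv), 0 °C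
Reagents that add atoms: none
Why: Dess–Martin oxidation gives the β,γ-epoxy ketone, whose acidic C11 proton allows an E1cB epoxide opening to the conjugated Z-enone that keeps the C9–O bond and hence C9 (R).

Step 9
Reactants: 12 γ-hydroxy enone acetonide
Product: 14 oxocenone aldehyde (CHO = C6 on C7; 7S,9R,13R), via enone diol 13 (not isolated)
Conditions: H5IO6, EtOAc, 0 °C to rt
Reagents that add atoms: none
Why: Periodic acid hydrolyses the terminal acetonide and cleaves the freed 1,2-diol at once (glycol cleavage), which exposes the C6 aldehyde without base so that C7 is not epimerised.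

Step 10
Reactants: 14 oxocenone aldehyde
Product: 17 (1S,3R,6R,8R,10R)-8-allyl-3-ethyl-10-hydroxy-2,7-dioxabicyclo[4.2.2]decan-4-one, via borate ester 15 (not isolated), via homoallylic alcohol 16 (not isolated)
Conditions: allylB(pin), CH2Cl2, 0 °C to rt; then MeOH, DBU (0.3 equiv), rt
Reagents that add atoms: allylboronic acid pinacol ester, C=CCB1OC(C)(C)C(C)(C)O1
Why: Allylboration through a closed Zimmerman–Traxler transition state adds the allyl group to the aldehyde only (the enone carbonyl is inert to allylB(pin)), and methanolysis of borate 15 frees the C6 hydroxyl of 16. DBU then catalyses a transannular oxa-Michael addition of O-a to C10, the β-carbon of the strained Z-enone; the closest known types are tandem allylation/oxa-Michael tetrahydropyran syntheses and transannular oxa-conjugate additions in cyclooctenones. The single new O-a–C10 bond closes the tetrahydropyran in the 6-exo-trig mode and, by the same bond, the eight-membered 1,4-dioxocane (C6, O-a, C10, C11, C12, C13, O-b, C7), which completes the 2,7-dioxabicyclo[4.2.2]decane. C6 (R) is set by the polar Felkin–Anh/Cornforth preference of the α-alkoxy aldehyde for the 6,7-anti adduct, and C10 (R) is dictated by C7 because only attack on the inner alkene face gives an out,out bridged bicycle. The step needs attack at C10 and not at C9 (the usual 5-exo outcome of electrophile-induced closures of oxocenes); the C12 carbonyl secures this electronically, and C9–OH lies on the opposite ring face and cannot compete. The addition is reversible, so the bicycle must be the thermodynamic sink; relief of enone strain and hemiketal formation between C9–OH and C12=O should help, and 17 is reduced without delay.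

Step 11
Reactants: 17 (1S,3R,6R,8R,10R)-8-allyl-3-ethyl-10-hydroxy-2,7-dioxabicyclo[4.2.2]decan-4-one
Product: 18 (1S,3R,4R,6R,8R,10R)-8-allyl-3-ethyl-2,7-dioxabicyclo[4.2.2]decane-4,10-diol
Conditions: NaBH4, CeCl3·7H2O, MeOH, −78 °C
Reagents that add atoms: none
Why: Luche-type borohydride reduction is fast and only weakly basic (no retro-Michael), and hydride should reach C12 from the face next to the short C6–O-a bridge, anti to the C13 ethyl group (Felkin–Anh) and to C9–OH, giving C12 (R).

Step 12
Reactants: 18 (1S,3R,4R,6R,8R,10R)-8-allyl-3-ethyl-2,7-dioxabicyclo[4.2.2]decane-4,10-diol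
Product: 19 (1S,3R,4S,6R,8R,10S)-8-allyl-4,10-dibromo-3-ethyl-2,7-dioxabicyclo[4.2.2]decane
Conditions: CBr4, P(n-C8H17)3, toluene, 70 °C
Reagents that add atoms: tetrabromomethane, BrC(Br)(Br)Br
Why: In this double Appel reaction bromide displaces both alkoxyphosphonium groups by SN2 from the open face next to the C6–O-a bridge, which inverts C9 and C12 to (S) and (S) and creates the cis C9–Br/C10–O-a relation. The two hydroxyls cannot etherify each other because that would need a trans bridge.

Step 13
Reactants: 19 (1S,3R,4S,6R,8R,10S)-8-allyl-4,10-dibromo-3-ethyl-2,7-dioxabicyclo[4.2.2]decane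
Product: 20 (E)-4-[(1S,3R,4S,6R,8R,10S)-4,10-dibromo-3-ethyl-2,7-dioxabicyclo[4.2.2]decan-8-yl]but-2-enal
Conditions: crotonaldehyde (5 equiv), second-generation Hoveyda–Grubbs catalyst (5 mol %), CH2Cl2, 40 °C
Reagents that add atoms: crotonaldehyde, C/C=C/C=O
Why: Cross metathesis of the only alkene, a reactive terminal one, with the electron-poor crotonaldehyde should give the conjugated enal as the E isomer under thermodynamic control.

Step 14
Reactants: 20 (E)-4-[(1S,3R,4S,6R,8R,10S)-4,10-dibromo-3-ethyl-2,7-dioxabicyclo[4.2.2]decan-8-yl]but-2-enal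
Product: 21 (1S,3R,4S,6R,8R,10S)-4,10-dibromo-3-ethyl-8-[(E)-pent-2-en-4-yn-1-yl]-2,7-dioxabicyclo[4.2.2]decane
Conditions: Me3SiCHN2, LiN(i-Pr)2, THF, −78 to 0 °C
Reagents that add atoms: (trimethylsilyl)diazomethane, C[Si](C)(C)C=[N+]=[N-]
Why: In the Colvin rearrangement, addition of lithiated Me3SiCHN2, Peterson-type loss of silanolate, loss of nitrogen and a 1,2-hydride shift of the alkylidene carbene give the terminal alkyne, leaving the E-alkene and both secondary bromides untouched at low temperature.

Compound list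
1 | 2-deoxy-D-ribose (open-chain form) | O=CC[C@H](O)[C@H](O)CO | starting material
2 | (2R,3S)-hex-5-ene-1,2,3-triol | C=CC[C@H](O)[C@H](O)CO | intermediate
3 | (S)-1-[(R)-2,2-dimethyl-1,3-dioxolan-4-yl]but-3-en-1-ol | C=CC[C@H](O)[C@H]1COC(C)(C)O1 | intermediate
4 | (S)-2-bromobutanoic acid | CC[C@H](Br)C(=O)O | starting material
5 | sodium (R)-2-{(S)-1-[(R)-2,2-dimethyl-1,3-dioxolan-4-yl]but-3-enyloxy}butanoate | C=CC[C@H](O[C@H](CC)C(=O)[O-])[C@H]1COC(C)(C)O1.[Na+] | intermediate
6 | methyl (R)-2-{(S)-1-[(R)-2,2-dimethyl-1,3-dioxolan-4-yl]but-3-enyloxy}butanoate | C=CC[C@H](O[C@H](CC)C(=O)OC)[C@H]1COC(C)(C)O1 | intermediate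
7 | (R)-2-{(S)-1-[(R)-2,2-dimethyl-1,3-dioxolan-4-yl]but-3-enyloxy}butanal | C=CC[C@H](O[C@H](CC)C=O)[C@H]1COC(C)(C)O1 | intermediate
8 | (3R,4R)-3-{(S)-1-[(R)-2,2-dimethyl-1,3-dioxolan-4-yl]but-3-enyloxy}hept-6-en-4-ol | C=CC[C@H](O[C@H](CC)[C@H](O)CC=C)[C@H]1COC(C)(C)O1 | intermediate
9 | (2R,3R,8S,Z)-8-[(R)-2,2-dimethyl-1,3-dioxolan-4-yl]-2-ethyl-3,4,7,8-tetrahydro-2H-oxocin-3-ol | CC[C@H]1O[C@@H](C/C=C\C[C@H]1O)[C@H]2COC(C)(C)O2 | intermediate
10 | epoxy alcohol, 9,10-epoxide syn to C12–OH (7S,9R,10S,12R,13R) | CC[C@H]1O[C@@H](C[C@H]3O[C@H]3C[C@H]1O)[C@H]2COC(C)(C)O2 | intermediate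
11 | epoxy ketone (7S,9R,10S,13R) | CC[C@H]1O[C@@H](C[C@H]3O[C@H]3CC1=O)[C@H]2COC(C)(C)O2 | intermediate
12 | γ-hydroxy enone acetonide (7S,9R,13R; Z) | CC[C@H]1O[C@@H](C[C@@H](O)/C=C\C1=O)[C@H]2COC(C)(C)O2 | intermediate
13 | enone diol (side chain CH(OH)CH2OH on C7) | CC[C@H]1O[C@@H](C[C@@H](O)/C=C\C1=O)[C@H](O)CO | intermediate
14 | oxocenone aldehyde (7S,9R,13R; Z) | CC[C@H]1O[C@@H](C[C@@H](O)/C=C\C1=O)C=O | intermediate
15 | pinacol borate ester of 16 (6R) | CC[C@H]1O[C@@H](C[C@@H](O)/C=C\C1=O)[C@H](OB2OC(C)(C)C(C)(C)O2)CC=C | intermediate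
16 | homoallylic alcohol (6R,7S,9R,13R; Z-enone) | CC[C@H]1O[C@@H](C[C@@H](O)/C=C\C1=O)[C@H](O)CC=C | intermediate
17 | (1S,3R,6R,8R,10R)-8-allyl-3-ethyl-10-hydroxy-2,7-dioxabicyclo[4.2.2]decan-4-one | C=CC[C@H]1O[C@@H]2CC(=O)[C@@H](CC)O[C@H]1C[C@H]2O | intermediate
18 | (1S,3R,4R,6R,8R,10R)-8-allyl-3-ethyl-2,7-dioxabicyclo[4.2.2]decane-4,10-diol | C=CC[C@H]1O[C@@H]2C[C@@H](O)[C@@H](CC)O[C@H]1C[C@H]2O | intermediate
19 | (1S,3R,4S,6R,8R,10S)-8-allyl-4,10-dibromo-3-ethyl-2,7-dioxabicyclo[4.2.2]decane | C=CC[C@H]1O[C@@H]2C[C@H](Br)[C@@H](CC)O[C@H]1C[C@@H]2Br | intermediate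
20 | (E)-4-[(1S,3R,4S,6R,8R,10S)-4,10-dibromo-3-ethyl-2,7-dioxabicyclo[4.2.2]decan-8-yl]but-2-enal | O=C/C=C/C[C@H]1O[C@@H]2C[C@H](Br)[C@@H](CC)O[C@H]1C[C@@H]2Br | intermediate
21 | (1S,3R,4S,6R,8R,10S)-4,10-dibromo-3-ethyl-8-[(E)-pent-2-en-4-yn-1-yl]-2,7-dioxabicyclo[4.2.2]decane | C#C/C=C/C[C@H]1O[C@@H]2C[C@H](Br)[C@@H](CC)O[C@H]1C[C@@H]2Br | target

Total step count: 14. Longest linear sequence: 14 steps (from 1).

Steps most likely to fail

**Step 10.**
- What may go wrong: the conjugate addition is reversible, so the strained bicycle may not be favoured over the open enone. The amine base may drain 16 by isomerisation of the γ-hydroxy enone. Facial selectivity of the allylation may be modest.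
- Fallback (a stronger acceptor whose adduct does not revert): the route sets out from 12. The C9 hydroxyl is oxidised with MnO2 to the ene-dione acetonide F1. H5IO6 leads through the ene-dione diol F2 to the ene-dione aldehyde F3. AllylB(pin) gives the borate ester F4 and, after methanolysis, the homoallylic alcohol F5. F5 should close onto C10 of the doubly activated alkene (six-membered ring, against a seven-membered ring at C11) to the bicyclic 9,12-diketone F6. Double reduction with NaBH4/CeCl3·7H2O from the face of the C6–O-a bridge comes back to the route at 18.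

**Step 12.**
- What may go wrong: O-a or O-b may take part in the departure of the phosphine oxide (oxiranium ions, hence retention or ring contraction), and E2 loss may occur at the hindered carbinols.
- Fallback: the route sets out from 18. Both hydroxyls are sulfonylated with ClCH2SO2Cl and pyridine to the bis(chloromethanesulfonate) F7. F7 is displaced in a separate step by LiBr in DMF at moderate temperature, which comes back to the route at 19.

**Step 7.**
- What may go wrong: facial selectivity may be poor or oxygen transfer slow in the medium ring.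
- Fallback: the route sets out from 9. The C12 hydroxyl is acylated (Boc2O, DMAP) to the tert-butyl carbonate F8. IBr at low temperature triggers an iodocarbonate cyclisation to the cyclic iodocarbonate F9: the carbonyl oxygen attacks C10 through a six-membered ring on the face of C12–O, and iodine ends on C9 on the other face. K2CO3 in MeOH cleaves the carbonate to the iodo diol F10, whose C10 alkoxide displaces iodide. This comes back to the route at 10 with the epoxide face fixed by C12.

Further compounds
F1 | step 10 | ene-dione acetonide (7S,13R; Z) | CC[C@H]1O[C@@H](CC(=O)/C=C\C1=O)[C@H]2COC(C)(C)O2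
F2 | step 10 | ene-dione diol | CC[C@H]1O[C@@H](CC(=O)/C=C\C1=O)[C@H](O)CO
F3 | step 10 | ene-dione aldehyde | CC[C@H]1O[C@@H](CC(=O)/C=C\C1=O)C=O
F4 | step 10 | pinacol borate ester of F5 | CC[C@H]1O[C@@H](CC(=O)/C=C\C1=O)[C@H](OB2OC(C)(C)C(C)(C)O2)CC=C
F5 | step 10 | homoallylic alcohol of the ene-dione (6R) | CC[C@H]1O[C@@H](CC(=O)/C=C\C1=O)[C@H](O)CC=C
F6 | step 10 | (1S,3R,6R,8R)-8-allyl-3-ethyl-2,7-dioxabicyclo[4.2.2]decane-4,10-dione | C=CC[C@H]1O[C@@H]2CC(=O)[C@@H](CC)O[C@H]1CC2=O
F7 | step 12 | bis(chloromethanesulfonate) of 18 | C=CC[C@H]1O[C@@H]2C[C@@H](OS(=O)(=O)CCl)[C@@H](CC)O[C@H]1C[C@H]2OS(=O)(=O)CCl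
F8 | step 7 | tert-butyl carbonate of 9 | CC[C@H]1O[C@@H](C/C=C\C[C@H]1OC(=O)OC(C)(C)C)[C@H]2COC(C)(C)O2
F9 | step 7 | cyclic iodocarbonate (9S,10S,12R) | CC[C@H]1O[C@@H](C[C@H](I)[C@@H]3C[C@H]1OC(=O)O3)[C@H]2COC(C)(C)O2
F10 | step 7 | iodo diol (9S,10S,12R) | CC[C@H]1O[C@@H](C[C@H](I)[C@@H](O)C[C@H]1O)[C@H]2COC(C)(C)O2
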